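# Proposed synthesis of (−)-epiafzelechin 3-O-gallate-(4β→8)-(−)-epicatechin 3-O-gallate (24)

## The problem

The target is (−)-epiafzelechin 3-O-gallate-(4β→8)-(−)-epicatechin 3-O-gallate. An upper 2-arylchroman (rings A, C, B) is joined from its C4 to C8 of a lower 2-arylchroman (rings D, F, E), and each C3 oxygen carries a galloyl ester. The five stereocentres (upper C2, C3, C4; lower C2, C3) are all R; both pyran rings are 2,3-cis and the upper one is 3,4-trans. Within a unit the C3 oxygen can control its neighbours: it steers a nucleophile to the opposite face of a C4 cation, and in an open chain a silyloxy group at C3 can direct hydride to an adjacent C2 ketone. Across the interflavan bond there is no useful control, so each unit needs its own source of absolute configuration. The 2,3-cis arrangement is the less accessible one, because closures in which a phenol displaces a leaving group at benzylic C2 either invert an ionisable centre or end in the trans series. The interflavan bond and both C2–O1 bonds are benzylic and open under acid, the thirteen phenols oxidise easily once free, and the gallates are base-labile esters that migrate to a neighbouring hydroxyl; esters must therefore come late and the last step must be neutral. The feature that allows the key step is the aryl ether bond O1–C8a of ring F, ortho to the interflavan carbon C8 of ring D. If C8a carries bromine, the benzylic C2 hydroxyl of an open C4–C3–C2 chain can be joined to it by palladium catalysis; C2 and C3 stay untouched, and a threo (2R,3R) chain becomes the cis ring directly. The price is that ring D is a bromoarene when it is joined to upper C4, and a bromoarene is a poor partner for the C4 cation.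

## Retrosynthesis

**End game.** Target 24 is traced to its per-benzylated, ring-A-dichlorinated form 23 (thirteen O–benzyl and two C–Cl bonds cut), 23 to diol 21 and acid 22 (two ester C–O bonds), and 21 to bis-silyl ether 20. Carrying the esters through the ring closure was rejected because an acyl group on O3 would migrate to a free neighbouring hydroxyl under base. Compound 20 holds only ethers, aryl halides and the interflavan bond. The forward steps need fluoride, a carbodiimide acylation and one buffered hydrogenolysis.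

**Key disconnection.** In 20 the bond O1–C8a of ring F is cut, giving bromo alcohol 19. The neighbouring cut O1–C2 would make C2 the electrophile, which inverts or ionises an electron-rich benzylic centre and must start from the erythro chain. Cutting O1–C8a leaves C2 and C3 as spectators, so the (2R,3R) pair of 19 already is the cis ring. Cutting the interflavan bond of 20 instead is the classical choice and is kept as a fallback. Precursor 19 has one ring fewer and the same stereocentres. The forward reaction asks that zerovalent palladium insert into a bromide with two ortho substituents, that only the C2 hydroxyl be arylated, and that C–O reductive elimination outrun β-hydride loss.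

**Carbinol from ketone.** The C2–H bond of 19 is cut, giving aryl ketone 18. A free benzylic hydroxyl would not survive the Lewis acid of the next disconnection, and a protecting group there would cost two steps. The ketone masks it, deactivates ring E as a competing nucleophile, and lets the C3 silyloxy group set C2 by Felkin–Anh hydride addition. The forward step must be syn-selective.

**Interflavan bond.** In 18 the bond C4–C8 is cut into C4 electrophile 14 and arene 17. The polarity is the natural one: the C4 cation is stabilised by O1 and two benzyloxy groups, and attack trans to O3 gives 4β. Ring D of 17, a brominated resorcinol diether, is however expected to be far less nucleophilic than the phloroglucinol-type ring A of the electrophile, which would otherwise condense with itself. Ring A of 14 is therefore blocked at C6 and C8 by chlorine. The forward step needs attack at the ring D position ortho to bromine and para to a benzyloxy group (C8), the site electrophiles prefer on 5-bromoresorcinol diethers, and not at C6 between the two ethers.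

**Activation and blocking of the upper unit.** The two C–Cl bonds of 14 are cut (13), then the C4–O bond (12). Oxidation precedes chlorination because hydride abstraction at C4 needs the electron-rich ring. Flavan 12 is a plain protected epiafzelechin.

**Upper heterocycle.** Ring C of 12 is opened at O1–C8a (bromo alcohol 11) and the carbinol is traced to ketone 10. This is the same pair of disconnections as in the lower unit, on a bromide with one ortho substituent. It gives the cis ring without the usual trans-to-cis oxidation–reduction and rehearses the key step.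

**Two ketones from one amide.** Ketones 10 and 17 are both cut at the aryl–carbonyl bond to Weinreb amide 7 and an aryl Grignard reagent (9 from bromide 8; 16 from bromide 15). One intermediate thus serves both units; rings B and E arrive as cheap aryl bromides.

**The common chain.** Amide 7 goes back through ester 6 to hydroxy ester 5. Its aryl–CH2 bond (C4–C4a) is cut to arylmagnesium 4 and methyl (R)-glycidate 3; 4 comes from iodide 2 and this from bromide 1. A chiral-pool amino acid with the aryl carbinol already in place was weighed for the lower chain. It would need nitrogen-to-oxygen exchange with retention beside an electron-rich benzylic alcohol and a protecting-group exchange, and would serve only one unit. Glycidate 3 supplies C3 with its oxygen and C4 as an electrophilic CH2 for both units, and leaves C2 to the Grignard reagent and the reduction.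

## Roads not taken

**Alternative 1:** The upper ring A would be made last by cutting its C4a–C8a bond back to the acyclic 3,5-dioxo ester A2, which already carries the complete lower flavan on C4 and the C2–C3 chain with ring B.
- Forward step: excess LDA deprotonates A2 several times, the C4a carbanion attacks the ester carbonyl, and loss of methoxide with enolisation gives the 2-substituted phloroglucinol A1, with ring C still open.
- Merits: no arene has to attack a C4 cation, so the weak nucleophilicity of a brominated ring D, self-condensation and the C6/C8 question all disappear. The lower unit could be any protected epicatechin.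
- Weak points: C2, C3 and C4 of the upper unit must be set in an open chain without help from the ring. The polyanion step exposes five benzyl ethers, two silyl ethers and an acetal to a large excess of strong base. The three new phenols of A1 must be told apart. Ring C then closes by displacement at benzylic C2 with inversion, the step the chosen plan avoids.
- Comparison: this road is better in the reliability of the fragment union and clearly longer. The chosen plan sets against it the chlorine-blocked electrophile 14 and a fallback that couples a closed lower flavan.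

**Alternative 2:** Ring D would be built last from four bonds (C5–C6, C6–C7, C8–C8a, C4a–C8a).
- Forward step: a photochemical Danheiser benzannulation. Irradiation of diazo enone A5, which carries the lower chain and ring E, triggers a Wolff rearrangement. The resulting ketene adds to silyloxyalkyne A4 on upper C4, and four-electron opening followed by six-electron closure gives phenol A3.
- Merits: the substitution pattern of ring D is programmed with no regiochemical choice, the union is neutral, and the interflavan bond is never made by cation chemistry. In these respects it is better than the arene coupling of step 11.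
- Weak points: A4 and A5 are specialised, sensitive partners that each need several steps. A3 must close ring F through O1–C2 with inversion at an electron-rich benzylic carbon, where ionisation threatens the configuration. The C7 silyl ether has to be exchanged for benzyl.
- Comparison: the chosen plan sets against the better regiocontrol a shorter sequence from the common amide 7 and a ring closure in which C2 is a spectator.

**Alternative 3:** Lower C3–C4 and O1–C2 would be cut together.
- Forward step: salicyl alcohol A7 (ring D on a galloylated upper unit) loses water. The heterodiene across C4, C4a, C8a and the phenol oxygen adds the (Z)-enol gallate A8 in a [4+2] sense and gives the per-benzylated target A6.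
- Merits: the most convergent road. One step closes ring F, sets both lower stereocentres as cis (suprafacial addition to the Z alkene) and installs the lower ester; A6 is one hydrogenolysis from the target.
- Weak points: the two faces of the heterodiene are told apart only by the remote upper unit across a rotating C4–C8 axis, so the (2R,3R) and (2S,3S) lower units are both expected. An enol ester is a reluctant partner for an inverse-demand addition, which leaves time for the heterodiene to dimerise. A8 must be made and kept geometrically pure.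
- Comparison: with facial control this road would be several steps shorter than the chosen one. The chosen plan sets against it certainty of absolute configuration: C3 from the chiral pool, C2 by substrate control, C4 by the ring.

Key step: step 13

Remark: the target is read as (2R,3R,4R)-epiafzelechin 3-O-gallate linked 4β→8 to (2R,3R)-epicatechin 3-O-gallate; compounds 1, 3, 8, 15 and 22 are taken to be commercial.

## Route

Step 1
Reactants: 1 1-bromo-3,5-bis(benzyloxy)benzene
Product: 2 1,5-bis(benzyloxy)-3-bromo-2-iodobenzene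
Conditions: NIS (1.0 equiv), TFA (cat.), MeCN, 0 °C → rt
Reagents that add atoms: N-iodosuccinimide, O=C1CCC(=O)N1I
Why: Electrophilic aromatic iodination of a 5-substituted resorcinol diether should occur para to one benzyloxy group and next to bromine, not at the more crowded position between the two ethers; one equivalent of NIS limits over-iodination.

Step 2
Reactants: 2 1,5-bis(benzyloxy)-3-bromo-2-iodobenzene; 3 methyl (R)-glycidate
Product: 5 methyl (2R)-3-[2-bromo-4,6-bis(benzyloxy)phenyl]-2-hydroxypropanoate, via arylmagnesium chloride 4 (not isolated)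
Conditions: i-PrMgCl·LiCl, THF, −40 °C; then CuI (10 mol%), 3, −40 → −15 °C
Reagents that add atoms: none
Why: Iodine–magnesium exchange is much faster than bromine–magnesium exchange, so 4 keeps its ortho bromide at low temperature. The copper-catalysed Grignard opening of the glycidic ester occurs at the unsubstituted epoxide carbon, so the stereocentre of 3 is untouched and becomes C3 (R) of a flavan unit.

Step 3
Reactants: 5 methyl (2R)-3-[2-bromo-4,6-bis(benzyloxy)phenyl]-2-hydroxypropanoate
Product: 6 methyl (2R)-3-[2-bromo-4,6-bis(benzyloxy)phenyl]-2-(triisopropylsilyloxy)propanoate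
Conditions: TIPSOTf, 2,6-lutidine, CH2Cl2, 0 °C
Reagents that add atoms: triisopropylsilyl triflate, CC(C)[Si](OS(=O)(=O)C(F)(F)F)(C(C)C)C(C)C
Why: Standard silylation of a secondary α-hydroxy ester with a silyl triflate and a hindered base. The triisopropylsilyl group is chosen because it should resist 1,2 oxygen-to-oxygen migration under the later carbonate conditions and gives a strong Felkin–Anh bias in the ketone reductions.

Step 4
Reactants: 6 methyl (2R)-3-[2-bromo-4,6-bis(benzyloxy)phenyl]-2-(triisopropylsilyloxy)propanoate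
Product: 7 (2R)-3-[2-bromo-4,6-bis(benzyloxy)phenyl]-N-methoxy-N-methyl-2-(triisopropylsilyloxy)propanamide
Conditions: MeNH(OMe)·HCl, i-PrMgCl, THF, −20 → 0 °C
Reagents that add atoms: N,O-dimethylhydroxylamine hydrochloride, CNOC.Cl
Why: Weinreb amide formation by aminolysis of the ester with the magnesium amide. The α-silyloxy stereocentre should not epimerise, and the hindered aryl bromide does not exchange with i-PrMgCl at this temperature.

Step 5
Reactants: 7 (2R)-3-[2-bromo-4,6-bis(benzyloxy)phenyl]-N-methoxy-N-methyl-2-(triisopropylsilyloxy)propanamide; 8 1-(benzyloxy)-4-bromobenzene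
Product: 10 (2R)-3-[2-bromo-4,6-bis(benzyloxy)phenyl]-1-[4-(benzyloxy)phenyl]-2-(triisopropylsilyloxy)propan-1-one, via arylmagnesium bromide 9 (not isolated)
Conditions: 8, Mg, THF, rt; then 7, THF, 0 °C; aq. NH4Cl
Reagents that add atoms: none
Why: Weinreb ketone synthesis: the chelated tetrahedral adduct survives until work-up, so the Grignard reagent adds only once and the α centre is kept.

Step 6
Reactants: 10 (2R)-3-[2-bromo-4,6-bis(benzyloxy)phenyl]-1-[4-(benzyloxy)phenyl]-2-(triisopropylsilyloxy)propan-1-one
Product: 11 (1R,2R)-3-[2-bromo-4,6-bis(benzyloxy)phenyl]-1-[4-(benzyloxy)phenyl]-2-(triisopropylsilyloxy)propan-1-ol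
Conditions: LiBH(s-Bu)3, THF, −78 °C
Reagents that add atoms: none
Why: Felkin–Anh addition of a bulky hydride: with the C–OSi bond perpendicular to the carbonyl group and hydride entering past the hydrogen atom, the (2R) ketone should give the (1R,2R) syn (threo) alcohol. The non-chelating silyl ether disfavours the chelated path to the anti isomer.

Step 7
Reactants: 11 (1R,2R)-3-[2-bromo-4,6-bis(benzyloxy)phenyl]-1-[4-(benzyloxy)phenyl]-2-(triisopropylsilyloxy)propan-1-ol
Product: 12 (2R,3R)-5,7-bis(benzyloxy)-2-[4-(benzyloxy)phenyl]-3-(triisopropylsilyloxy)chroman (5,7,4'-tri-O-benzyl-3-O-triisopropylsilyl-(−)-epiafzelechin)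
Conditions: Pd(OAc)2 (5 mol%), 2-(di-tert-butylphosphino)-1,1'-binaphthyl, Cs2CO3, toluene, 70 °C
Reagents that add atoms: none
Why: Palladium-catalysed intramolecular aryl etherification (Buchwald–Hartwig C–O coupling) of a secondary alcohol with an aryl bromide that has one ortho substituent. C2 and C3 take no part, so the threo pair becomes the 2,3-cis ring of epiafzelechin.

Step 8
Reactants: 12 5,7,4'-tri-O-benzyl-3-O-triisopropylsilyl-(−)-epiafzelechin
Product: 13 4β-(2-ethoxyethoxy)-5,7,4'-tri-O-benzyl-3-O-triisopropylsilyl-(−)-epiafzelechin (4-alkoxy group trans to the 3-silyloxy group)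
Conditions: DDQ, 2-ethoxyethanol, CH2Cl2, rt
Reagents that add atoms: 2-ethoxyethanol, CCOCCO
Why: Oxidative benzylic functionalisation: DDQ abstracts hydride from C4, whose cation is stabilised by O1 and the 5- and 7-benzyloxy groups, and the alcohol adds trans to the 3-silyloxy group. This is the usual C4 activation of benzylated flavan-3-ols.

Step 9
Reactants: 13 4β-(2-ethoxyethoxy)-5,7,4'-tri-O-benzyl-3-O-triisopropylsilyl-(−)-epiafzelechin
Product: 14 6,8-dichloro-4β-(2-ethoxyethoxy)-5,7,4'-tri-O-benzyl-3-O-triisopropylsilyl-(−)-epiafzelechin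
Conditions: NCS (2.2 equiv), DMF, 0 °C → rt
Reagents that add atoms: N-chlorosuccinimide, O=C1CCC(=O)N1Cl
Why: Electrophilic chlorination at the only strongly activated free positions, C6 and C8 of ring A. The chlorines block ring A as a nucleophile in step 11, should survive the palladium step and leave in step 16.

Step 10
Reactants: 7 (2R)-3-[2-bromo-4,6-bis(benzyloxy)phenyl]-N-methoxy-N-methyl-2-(triisopropylsilyloxy)propanamide; 15 4-bromo-1,2-bis(benzyloxy)benzene
Product: 17 (2R)-3-[2-bromo-4,6-bis(benzyloxy)phenyl]-1-[3,4-bis(benzyloxy)phenyl]-2-(triisopropylsilyloxy)propan-1-one, via arylmagnesium bromide 16 (not isolated)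
Conditions: 15, Mg, THF, rt; then 7, THF, 0 °C; aq. NH4Cl
Reagents that add atoms: none
Why: Weinreb ketone synthesis as in step 5; it brings in ring E and the latent C2 carbinol carbon of the lower unit.

Step 11
Reactants: 14 6,8-dichloro-4β-(2-ethoxyethoxy)-5,7,4'-tri-O-benzyl-3-O-triisopropylsilyl-(−)-epiafzelechin; 17 (2R)-3-[2-bromo-4,6-bis(benzyloxy)phenyl]-1-[3,4-bis(benzyloxy)phenyl]-2-(triisopropylsilyloxy)propan-1-one
Product: 18 6,8-dichloro-5,7,4'-tri-O-benzyl-3-O-triisopropylsilyl-(−)-epiafzelechin bearing at C4 (4β, trans to O3) a 2-bromo-4,6-bis(benzyloxy)-3-[(2R)-3-[3,4-bis(benzyloxy)phenyl]-3-oxo-2-(triisopropylsilyloxy)propyl]phenyl group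
Conditions: 17 (2 equiv), TMSOTf (0.2 equiv), CH2Cl2, −78 → −30 °C; Et3N quench
Reagents that add atoms: none
Why: Lewis-acid-mediated Friedel–Crafts arylation at C4 of a 4-alkoxyflavan, the standard interflavan coupling, run with a halogen-capped electrophile so that only ring D of 17 can act as nucleophile. Attack is expected at the ring D position ortho to bromine and para to a benzyloxy group (C8), from the face trans to the 3-silyloxy group, which sets C4 as 4β. Ring E is deactivated by the ketone.

Step 12
Reactants: 18 the coupled ketone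
Product: 19 6,8-dichloro-5,7,4'-tri-O-benzyl-3-O-triisopropylsilyl-(−)-epiafzelechin bearing at C4 (4β) a 2-bromo-4,6-bis(benzyloxy)-3-[(2R,3R)-3-[3,4-bis(benzyloxy)phenyl]-3-hydroxy-2-(triisopropylsilyloxy)propyl]phenyl group
Conditions: LiBH(s-Bu)3, THF, −78 °C
Reagents that add atoms: none
Why: Felkin–Anh hydride addition as in step 6; the lower C3 silyloxy group should direct hydride to give the (2R,3R) threo carbinol. Aryl halides and ethers are inert to the borohydride.

Step 13
Reactants: 19 the bromo alcohol
Product: 20 6,8-dichloro-5,7,4'-tri-O-benzyl-3-O-triisopropylsilyl-(−)-epiafzelechin-(4β→8)-5,7,3',4'-tetra-O-benzyl-3-O-triisopropylsilyl-(−)-epicatechin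
Conditions: Pd(OAc)2 (10 mol%), 2-(di-tert-butylphosphino)-1,1'-binaphthyl (12 mol%), Cs2CO3, toluene, 80 °C
Reagents that add atoms: none
Why: Pd(OAc)2 is reduced in situ to a monoligated zerovalent palladium species that inserts into the C8a–Br bond of ring D; carbonate then exchanges bromide on divalent palladium for the lower C2 alkoxide, and C–O reductive elimination forms the O1–C8a bond. The closest known reaction type is the palladium-catalysed intramolecular etherification of aryl bromides with secondary alcohols to chromans (Buchwald–Hartwig C–O coupling), already used on the simpler bromide in step 7. Ring F closes by reductive elimination from a seven-membered oxapalladacycle, which amounts to a 6-exo attack of the C2 oxygen on C8a. No stereocentre is formed and none reacts: C2 keeps its oxygen, so the (2R,3R) threo chain of 19 becomes the 2,3-cis ring with retention. Selectivity among the three carbon–halogen bonds should follow from electronics and bond strength: the bromide has only meta alkoxy groups, whereas the two ring A chlorides are stronger bonds ortho and para to three alkoxy groups and should not undergo oxidative addition at 80 °C. Selectivity among the oxygens rests on the single free hydroxyl at lower C2; the triisopropylsilyl group at lower C3 should not shift to the C2 alkoxide, which would open the way to a five-membered ring. The bulky di-tert-butylbiarylphosphine favours C–O reductive elimination over β-hydride loss from the benzylic alkoxide and, with the intramolecular setting, must compensate for the two ortho substituents of the bromide.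

Step 14
Reactants: 20 the bis-silyl ether
Product: 21 6,8-dichloro-5,7,4'-tri-O-benzyl-(−)-epiafzelechin-(4β→8)-5,7,3',4'-tetra-O-benzyl-(−)-epicatechin (both C3 hydroxyls free)
Conditions: Bu4NF, THF, rt → 45 °C
Reagents that add atoms: none
Why: Fluoride cleavage of both secondary silyl ethers; benzyl ethers, aryl chlorides and the interflavan bond are inert to fluoride.

Step 15
Reactants: 21 the diol; 22 3,4,5-tris(benzyloxy)benzoic acid
Product: 23 3,3'-bis-O-[3,4,5-tris(benzyloxy)benzoyl] derivative of 21
Conditions: 22 (3 equiv), DCC, DMAP, CH2Cl2, rt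
Reagents that add atoms: none
Why: Steglich esterification of the two hindered secondary alcohols with excess acid; no phenol is free, so acylation is confined to the two C3 oxygens.

Step 16
Reactants: 23 the per-benzylated dichloro digallate
Product: 24 (−)-epiafzelechin 3-O-gallate-(4β→8)-(−)-epicatechin 3-O-gallate
Conditions: H2 (1 atm), Pd(OH)2/C, NaOAc, THF/MeOH/H2O, rt
Reagents that add atoms: none
Why: Hydrogenolysis over Pd(OH)2/C should cleave the thirteen benzyl ethers and, with acetate as acid scavenger, the two aryl C–Cl bonds. The medium stays near neutral, so the interflavan bond, the pyran C2–O bonds and the gallates should survive.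

## Compound list

1 | 1-bromo-3,5-bis(benzyloxy)benzene | Brc1cc(OCc2ccccc2)cc(OCc2ccccc2)c1 | starting material
2 | 1,5-bis(benzyloxy)-3-bromo-2-iodobenzene | Brc1cc(OCc2ccccc2)cc(OCc2ccccc2)c1I | intermediate
3 | methyl (R)-glycidate (methyl (2R)-oxirane-2-carboxylate) | COC(=O)[C@H]1CO1 | starting material
4 | [2-bromo-4,6-bis(benzyloxy)phenyl]magnesium chloride (LiCl complex) | Cl[Mg]c1c(Br)cc(OCc2ccccc2)cc1OCc1ccccc1 | intermediate
5 | methyl (2R)-3-[2-bromo-4,6-bis(benzyloxy)phenyl]-2-hydroxypropanoate | Brc1cc(OCc2ccccc2)cc(OCc2ccccc2)c1C[C@@H](O)C(=O)OC | intermediate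
6 | methyl (2R)-3-[2-bromo-4,6-bis(benzyloxy)phenyl]-2-(triisopropylsilyloxy)propanoate | Brc1cc(OCc2ccccc2)cc(OCc2ccccc2)c1C[C@@H](O[Si](C(C)C)(C(C)C)C(C)C)C(=O)OC | intermediate
7 | (2R)-3-[2-bromo-4,6-bis(benzyloxy)phenyl]-N-methoxy-N-methyl-2-(triisopropylsilyloxy)propanamide | Brc1cc(OCc2ccccc2)cc(OCc2ccccc2)c1C[C@@H](O[Si](C(C)C)(C(C)C)C(C)C)C(=O)N(C)OC | intermediate
8 | 1-(benzyloxy)-4-bromobenzene | Brc1ccc(OCc2ccccc2)cc1 | starting material
9 | [4-(benzyloxy)phenyl]magnesium bromide | Br[Mg]c1ccc(OCc2ccccc2)cc1 | intermediate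
10 | (2R)-3-[2-bromo-4,6-bis(benzyloxy)phenyl]-1-[4-(benzyloxy)phenyl]-2-(triisopropylsilyloxy)propan-1-one | Brc1cc(OCc2ccccc2)cc(OCc2ccccc2)c1C[C@@H](O[Si](C(C)C)(C(C)C)C(C)C)C(=O)c1ccc(OCc2ccccc2)cc1 | intermediate
11 | (1R,2R)-3-[2-bromo-4,6-bis(benzyloxy)phenyl]-1-[4-(benzyloxy)phenyl]-2-(triisopropylsilyloxy)propan-1-ol | Brc1cc(OCc2ccccc2)cc(OCc2ccccc2)c1C[C@@H](O[Si](C(C)C)(C(C)C)C(C)C)[C@H](O)c1ccc(OCc2ccccc2)cc1 | intermediate
12 | (2R,3R)-5,7-bis(benzyloxy)-2-[4-(benzyloxy)phenyl]-3-(triisopropylsilyloxy)chroman | CC(C)[Si](C(C)C)(C(C)C)O[C@@H]1Cc2c(OCc3ccccc3)cc(OCc3ccccc3)cc2O[C@@H]1c1ccc(OCc2ccccc2)cc1 | intermediate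
13 | 4β-(2-ethoxyethoxy) derivative of 12 (4-alkoxy trans to 3-silyloxy) | CC(C)[Si](C(C)C)(C(C)C)O[C@@H]1[C@@H](OCCOCC)c2c(OCc3ccccc3)cc(OCc3ccccc3)cc2O[C@@H]1c1ccc(OCc2ccccc2)cc1 | intermediate
14 | 6,8-dichloro derivative of 13 | CC(C)[Si](C(C)C)(C(C)C)O[C@@H]1[C@@H](OCCOCC)c2c(OCc3ccccc3)c(Cl)c(OCc3ccccc3)c(Cl)c2O[C@@H]1c1ccc(OCc2ccccc2)cc1 | intermediate
15 | 4-bromo-1,2-bis(benzyloxy)benzene | Brc1ccc(OCc2ccccc2)c(OCc2ccccc2)c1 | starting material
16 | [3,4-bis(benzyloxy)phenyl]magnesium bromide | Br[Mg]c1ccc(OCc2ccccc2)c(OCc2ccccc2)c1 | intermediate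
17 | (2R)-3-[2-bromo-4,6-bis(benzyloxy)phenyl]-1-[3,4-bis(benzyloxy)phenyl]-2-(triisopropylsilyloxy)propan-1-one | Brc1cc(OCc2ccccc2)cc(OCc2ccccc2)c1C[C@@H](O[Si](C(C)C)(C(C)C)C(C)C)C(=O)c1ccc(OCc2ccccc2)c(OCc2ccccc2)c1 | intermediate
18 | upper 6,8-dichloro flavan with C4 (4β) joined to ring D; ring D carries Br at C8a and the (2R)-3-aryl-3-oxo-2-(triisopropylsilyloxy)propyl chain at C4a | CC(C)[Si](C(C)C)(C(C)C)O[C@@H]1[C@@H](c2c(OCc3ccccc3)cc(OCc3ccccc3)c(C[C@@H](O[Si](C(C)C)(C(C)C)C(C)C)C(=O)c3ccc(OCc4ccccc4)c(OCc4ccccc4)c3)c2Br)c2c(OCc3ccccc3)c(Cl)c(OCc3ccccc3)c(Cl)c2O[C@@H]1c1ccc(OCc2ccccc2)cc1 | intermediate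
19 | as 18 with the (2R,3R)-3-aryl-3-hydroxy-2-(triisopropylsilyloxy)propyl chain (lower C2 carbinol R, lower C3 R) | CC(C)[Si](C(C)C)(C(C)C)O[C@@H]1[C@@H](c2c(OCc3ccccc3)cc(OCc3ccccc3)c(C[C@@H](O[Si](C(C)C)(C(C)C)C(C)C)[C@H](O)c3ccc(OCc4ccccc4)c(OCc4ccccc4)c3)c2Br)c2c(OCc3ccccc3)c(Cl)c(OCc3ccccc3)c(Cl)c2O[C@@H]1c1ccc(OCc2ccccc2)cc1 | intermediate
20 | 6,8-dichloro-5,7,4'-tri-O-benzyl-3-O-triisopropylsilyl-epiafzelechin-(4β→8)-5,7,3',4'-tetra-O-benzyl-3-O-triisopropylsilyl-epicatechin | CC(C)[Si](C(C)C)(C(C)C)O[C@@H]1[C@@H](c2c(OCc3ccccc3)cc(OCc3ccccc3)c3c2O[C@H](c2ccc(OCc4ccccc4)c(OCc4ccccc4)c2)[C@H](O[Si](C(C)C)(C(C)C)C(C)C)C3)c2c(OCc3ccccc3)c(Cl)c(OCc3ccccc3)c(Cl)c2O[C@@H]1c1ccc(OCc2ccccc2)cc1 | intermediate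
21 | 3,3'-diol obtained from 20 | O[C@@H]1[C@@H](c2c(OCc3ccccc3)cc(OCc3ccccc3)c3c2O[C@H](c2ccc(OCc4ccccc4)c(OCc4ccccc4)c2)[C@H](O)C3)c2c(OCc3ccccc3)c(Cl)c(OCc3ccccc3)c(Cl)c2O[C@@H]1c1ccc(OCc2ccccc2)cc1 | intermediate
22 | 3,4,5-tris(benzyloxy)benzoic acid | OC(=O)c1cc(OCc2ccccc2)c(OCc2ccccc2)c(OCc2ccccc2)c1 | starting material
23 | 3,3'-bis-O-[3,4,5-tris(benzyloxy)benzoyl] derivative of 21 | O=C(O[C@@H]1[C@@H](c2c(OCc3ccccc3)cc(OCc3ccccc3)c3c2O[C@H](c2ccc(OCc4ccccc4)c(OCc4ccccc4)c2)[C@H](OC(=O)c2cc(OCc4ccccc4)c(OCc4ccccc4)c(OCc4ccccc4)c2)C3)c2c(OCc3ccccc3)c(Cl)c(OCc3ccccc3)c(Cl)c2O[C@@H]1c1ccc(OCc2ccccc2)cc1)c1cc(OCc2ccccc2)c(OCc2ccccc2)c(OCc2ccccc2)c1 | intermediate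
24 | (−)-epiafzelechin 3-O-gallate-(4β→8)-(−)-epicatechin 3-O-gallate | O=C(O[C@@H]1[C@@H](c2c(O)cc(O)c3c2O[C@H](c2ccc(O)c(O)c2)[C@H](OC(=O)c2cc(O)c(O)c(O)c2)C3)c2c(O)cc(O)cc2O[C@@H]1c1ccc(O)cc1)c1cc(O)c(O)c(O)c1 | target

## Step count and risk

Total: 16 steps. Longest linear sequence: 15 steps (1 → 2 → 5 → 6 → 7 → 10 → 11 → 12 → 13 → 14 → 18 → 19 → 20 → 21 → 23 → 24); step 10 is the only side branch.

Least certain steps:

**Step 13 (key step).** Oxidative addition may be slow at a bromide flanked by the bulky flavanyl group and the benzylic methylene. That would leave time for β-hydride elimination from the palladium alkoxide (oxidation of the carbinol with reduction of the C–Br bond) or for silyl migration to the C2 oxygen. The fallback closes ring F before the interflavan bond is made. It sets out from 17: reduction with LiBH(s-Bu)3 as in step 6 should give (1R,2R)-3-[2-bromo-4,6-bis(benzyloxy)phenyl]-1-[3,4-bis(benzyloxy)phenyl]-2-(triisopropylsilyloxy)propan-1-ol F1. Its bromide has one ortho substituent and should cyclise under the conditions of step 7 to 5,7,3',4'-tetra-O-benzyl-3-O-triisopropylsilyl-(−)-epicatechin F2. F2 is a fully activated phloroglucinol-type nucleophile and would be coupled at C8 with the capped electrophile 14 (TMSOTf, CH2Cl2, −78 → −30 °C), returning to the route at 20. The O1–C8a construction is kept, but the late closure is given up.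

**Step 11.** The brominated ring D may capture the C4 cation too slowly, so that elimination or decomposition of the cation takes over, or attack may occur at C6 between the two benzyloxy groups. The fallback changes the order of bond formation and sets out from 14 and 1. Bromide 1 is unhindered, has two equivalent positions ortho to bromine, and can be used in large excess. It would be arylated by 14 (TMSOTf) to give the 6,8-dichloro flavan with a 4β-[2-bromo-4,6-bis(benzyloxy)phenyl] group F3. The ring D C–H between bromine and the benzyloxy group is the only one acidified by a halogen; magnesiation there with TMPMgCl·LiCl and CuI-catalysed opening of 3 would give the ring D (2R)-2-hydroxypropanoate methyl ester F4. Silylation (TIPSOTf, 2,6-lutidine) gives the silyl ether F5, aminolysis as in step 4 the Weinreb amide F6, and addition of Grignard reagent 16 returns to the route at 18.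

**Step 12.** Hydride delivery to the crowded ketone may show poor facial selectivity; the (2S) epimer would end in a trans ring. The fallback sets the carbinol centre under catalyst control before the coupling and sets out from 17. Noyori transfer hydrogenation with RuCl(p-cymene)[(S,S)-TsDPEN] in HCO2H/Et3N, where the aryl ketone is placed by the catalyst, should give the alcohol F1 described above. Protection (TESCl, imidazole) gives the triethylsilyl ether F7. Coupling with 14 as in step 11 gives the C2-O-triethylsilyl ether of 19, F8. Selective cleavage of the triethylsilyl ether beside two triisopropylsilyl ethers (HF·pyridine, THF/pyridine, 0 °C) returns to the route at 19.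

**Step 16.** Hydrogenolysis of the two electron-rich C–Cl bonds may stay incomplete, or chloride may slow the catalyst so that the prolonged reaction costs ester or interflavan integrity. The fallback removes the chlorines in homogeneous solution before the esters exist and sets out from 20. Hydrodechlorination with (IPr)Pd(allyl)Cl (IPr = 1,3-bis(2,6-diisopropylphenyl)imidazol-2-ylidene), NaOt-Bu and i-PrOH in toluene at 60 °C spares benzyl and silyl ethers and should give the chlorine-free bis-silyl ether F9. Bu4NF gives the chlorine-free diol F10, Steglich esterification with 22 the chlorine-free per-benzylated digallate F11, and hydrogenolysis over Pd(OH)2/C without base returns to the route at 24.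

## Further compounds

F1 | step 13 | (1R,2R)-3-[2-bromo-4,6-bis(benzyloxy)phenyl]-1-[3,4-bis(benzyloxy)phenyl]-2-(triisopropylsilyloxy)propan-1-ol | Brc1cc(OCc2ccccc2)cc(OCc2ccccc2)c1C[C@@H](O[Si](C(C)C)(C(C)C)C(C)C)[C@H](O)c1ccc(OCc2ccccc2)c(OCc2ccccc2)c1
F2 | step 13 | 5,7,3',4'-tetra-O-benzyl-3-O-triisopropylsilyl-(−)-epicatechin | CC(C)[Si](C(C)C)(C(C)C)O[C@@H]1Cc2c(OCc3ccccc3)cc(OCc3ccccc3)cc2O[C@@H]1c1ccc(OCc2ccccc2)c(OCc2ccccc2)c1
F3 | step 11 | 6,8-dichloro-4β-[2-bromo-4,6-bis(benzyloxy)phenyl]-5,7,4'-tri-O-benzyl-3-O-triisopropylsilyl-epiafzelechin | CC(C)[Si](C(C)C)(C(C)C)O[C@@H]1[C@@H](c2c(OCc3ccccc3)cc(OCc3ccccc3)cc2Br)c2c(OCc3ccccc3)c(Cl)c(OCc3ccccc3)c(Cl)c2O[C@@H]1c1ccc(OCc2ccccc2)cc1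
F4 | step 11 | F3 carrying a (2R)-2-hydroxy-3-methoxy-3-oxopropyl group on ring D between Br and OBn | CC(C)[Si](C(C)C)(C(C)C)O[C@@H]1[C@@H](c2c(OCc3ccccc3)cc(OCc3ccccc3)c(C[C@@H](O)C(=O)OC)c2Br)c2c(OCc3ccccc3)c(Cl)c(OCc3ccccc3)c(Cl)c2O[C@@H]1c1ccc(OCc2ccccc2)cc1
F5 | step 11 | triisopropylsilyl ether of F4 | CC(C)[Si](C(C)C)(C(C)C)O[C@@H]1[C@@H](c2c(OCc3ccccc3)cc(OCc3ccccc3)c(C[C@@H](O[Si](C(C)C)(C(C)C)C(C)C)C(=O)OC)c2Br)c2c(OCc3ccccc3)c(Cl)c(OCc3ccccc3)c(Cl)c2O[C@@H]1c1ccc(OCc2ccccc2)cc1
F6 | step 11 | N-methoxy-N-methyl amide from F5 | CC(C)[Si](C(C)C)(C(C)C)O[C@@H]1[C@@H](c2c(OCc3ccccc3)cc(OCc3ccccc3)c(C[C@@H](O[Si](C(C)C)(C(C)C)C(C)C)C(=O)N(C)OC)c2Br)c2c(OCc3ccccc3)c(Cl)c(OCc3ccccc3)c(Cl)c2O[C@@H]1c1ccc(OCc2ccccc2)cc1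
F7 | step 12 | triethylsilyl ether of F1 | Brc1cc(OCc2ccccc2)cc(OCc2ccccc2)c1C[C@@H](O[Si](C(C)C)(C(C)C)C(C)C)[C@H](O[Si](CC)(CC)CC)c1ccc(OCc2ccccc2)c(OCc2ccccc2)c1
F8 | step 12 | C2-O-triethylsilyl ether of 19 | CC(C)[Si](C(C)C)(C(C)C)O[C@@H]1[C@@H](c2c(OCc3ccccc3)cc(OCc3ccccc3)c(C[C@@H](O[Si](C(C)C)(C(C)C)C(C)C)[C@H](O[Si](CC)(CC)CC)c3ccc(OCc4ccccc4)c(OCc4ccccc4)c3)c2Br)c2c(OCc3ccccc3)c(Cl)c(OCc3ccccc3)c(Cl)c2O[C@@H]1c1ccc(OCc2ccccc2)cc1
F9 | step 16 | chlorine-free analogue of 20 | CC(C)[Si](C(C)C)(C(C)C)O[C@@H]1[C@@H](c2c(OCc3ccccc3)cc(OCc3ccccc3)c3c2O[C@H](c2ccc(OCc4ccccc4)c(OCc4ccccc4)c2)[C@H](O[Si](C(C)C)(C(C)C)C(C)C)C3)c2c(OCc3ccccc3)cc(OCc3ccccc3)cc2O[C@@H]1c1ccc(OCc2ccccc2)cc1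
F10 | step 16 | chlorine-free analogue of 21 | O[C@@H]1[C@@H](c2c(OCc3ccccc3)cc(OCc3ccccc3)c3c2O[C@H](c2ccc(OCc4ccccc4)c(OCc4ccccc4)c2)[C@H](O)C3)c2c(OCc3ccccc3)cc(OCc3ccccc3)cc2O[C@@H]1c1ccc(OCc2ccccc2)cc1
F11 | step 16 | chlorine-free analogue of 23 | O=C(O[C@@H]1[C@@H](c2c(OCc3ccccc3)cc(OCc3ccccc3)c3c2O[C@H](c2ccc(OCc4ccccc4)c(OCc4ccccc4)c2)[C@H](OC(=O)c2cc(OCc4ccccc4)c(OCc4ccccc4)c(OCc4ccccc4)c2)C3)c2c(OCc3ccccc3)cc(OCc3ccccc3)cc2O[C@@H]1c1ccc(OCc2ccccc2)cc1)c1cc(OCc2ccccc2)c(OCc2ccccc2)c(OCc2ccccc2)c1
A1 | alternative 1 | 2-substituted phloroglucinol (ring A formed, ring C open) | Oc1cc(O)cc(O)c1[C@H](c2c(OCc5ccccc5)cc(OCc5ccccc5)c3c2O[C@H](c7ccc(OCc5ccccc5)c(OCc5ccccc5)c7)[C@H](O[Si](C)(C)C(C)(C)C)C3)[C@@H](OCOC)[C@@H](O[Si](CC)(CC)CC)c7ccc(OCc5ccccc5)cc7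
A2 | alternative 1 | methyl 3,5-dioxoheptanoate carrying at C7 the lower flavan and the protected C2–C3 chain with ring B | COC(=O)CC(=O)CC(=O)C[C@H](c2c(OCc5ccccc5)cc(OCc5ccccc5)c3c2O[C@H](c7ccc(OCc5ccccc5)c(OCc5ccccc5)c7)[C@H](O[Si](C)(C)C(C)(C)C)C3)[C@@H](OCOC)[C@@H](O[Si](CC)(CC)CC)c7ccc(OCc5ccccc5)cc7
A3 | alternative 2 | ring D phenol joining the upper flavan and the open lower chain | CC(C)(C)[Si](C)(C)O[C@@H]1[C@@H](c2c(O[Si](C(C)C)(C(C)C)C(C)C)cc(OCc5ccccc5)c(C[C@@H](O[Si](C)(C)C(C)(C)C)[C@@H](O[Si](CC)(CC)CC)c7ccc(OCc5ccccc5)c(OCc5ccccc5)c7)c2O)c3c(OCc5ccccc5)cc(OCc5ccccc5)cc3O[C@@H]1c7ccc(OCc5ccccc5)cc7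
A4 | alternative 2 | upper flavan with a (triisopropylsilyloxy)ethynyl group at C4 | CC(C)(C)[Si](C)(C)O[C@@H]1[C@@H](C#CO[Si](C(C)C)(C(C)C)C(C)C)c3c(OCc5ccccc5)cc(OCc5ccccc5)cc3O[C@@H]1c7ccc(OCc5ccccc5)cc7
A5 | alternative 2 | 3-(benzyloxy)-1-diazoalk-3-en-2-one carrying the silylated lower chain and ring E | [N-]=[N+]=CC(=O)C(OCc1ccccc1)=CC[C@@H](O[Si](C)(C)C(C)(C)C)[C@@H](O[Si](CC)(CC)CC)c1ccc(OCc2ccccc2)c(OCc2ccccc2)c1
A6 | alternative 3 | per-benzylated target | O=C(c6cc(OCc5ccccc5)c(OCc5ccccc5)c(OCc5ccccc5)c6)O[C@@H]1[C@@H](c2c(OCc5ccccc5)cc(OCc5ccccc5)c3c2O[C@H](c7ccc(OCc5ccccc5)c(OCc5ccccc5)c7)[C@H](OC(=O)c6cc(OCc5ccccc5)c(OCc5ccccc5)c(OCc5ccccc5)c6)C3)c4c(OCc5ccccc5)cc(OCc5ccccc5)cc4O[C@@H]1c7ccc(OCc5ccccc5)cc7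
A7 | alternative 3 | ring D salicyl alcohol on the galloylated upper unit | O=C(c6cc(OCc5ccccc5)c(OCc5ccccc5)c(OCc5ccccc5)c6)O[C@@H]1[C@@H](c2c(OCc5ccccc5)cc(OCc5ccccc5)c(CO)c2O)c4c(OCc5ccccc5)cc(OCc5ccccc5)cc4O[C@@H]1c7ccc(OCc5ccccc5)cc7
A8 | alternative 3 | (Z)-2-[3,4-bis(benzyloxy)phenyl]ethenyl 3,4,5-tris(benzyloxy)benzoate | O=C(O/C=C\c1ccc(OCc2ccccc2)c(OCc2ccccc2)c1)c1cc(OCc2ccccc2)c(OCc2ccccc2)c(OCc2ccccc2)c1
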